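## The problem

The target (18) is an 8-O-4' neolignan. Ring A (4-hydroxy-3,5-dimethoxyphenyl) carries the glycerol chain C7–C8–C9, and the C8 oxygen is the phenolic oxygen O4' of ring B, a 2,6-dimethoxyphenoxy ring with a 2,3-dihydroxypropyl chain (C7'–C8'–C9') at C1', para to the ether. No ring has to be closed: two tetrasubstituted arenes are joined through an acyclic secondary alkyl aryl ether, and two short polyol chains are built. There are three stereocentres. C7 (S) and C8 (R) are adjacent and erythro, so one can direct the other. C8' (S) sits across ring B, seven bonds from C8, and can only be set by a reagent or bought. The erythro relation is the hard part of the C7/C8 pair: hydride delivery to an α-aryloxy ketone under Felkin–Anh control or within a β-keto ester chelate is expected to lean toward threo, so erythro must come from a C7–C8 bond formation or from an inversion. The fragile sites are the C7 carbinol (benzylic to an electron-rich ring, prone to acid ionisation, to quinone methide formation once the para phenol is free, and to hydrogenolysis) and the C8–H of any carbonyl precursor (epimerisation, β-elimination). The free phenolic tetraol is very polar and should appear only at the end. The key step is possible because C1' is para to O4' and flanked by the unsubstituted C2' and C6', so a bromide there is unhindered and is the only carbon–halogen bond. C7' is a plain methylene, so it can be the terminal carbon of an epoxide whose other carbon already is C8'.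

## Retrosynthesis

18 to 17 to 16. Only protecting groups are removed at the end. The two O–benzyl bonds of 17 (ring A phenol and C9' alcohol) are cut last by neutral hydrogenolysis. The acetonide of 16 is hydrolysed one step earlier, because the C7 carbinol ionises far less readily while the para oxygen is still benzylated; the reverse order would expose a para-hydroxybenzyl ether to acid. Using benzyl on both oxygens means one reagent frees both, and by then the aryl bromide is gone.

16 to 13 plus 14. The C1'–C7' bond is cut so that C8' arrives resolved inside a three-carbon unit. The neighbouring options are weaker: allylation at C1' followed by asymmetric dihydroxylation relies on a terminal allylarene, a poor substrate class for that reaction, and carrying the chain on ring B from the start drags a third stereocentre and two more protected oxygens through the aldol and inversion steps. After this cut, 13 holds only the C7/C8 pair and 14 is a commercial single enantiomer. The forward reaction must join two electrophiles, open the epoxide at its terminal carbon through iodohydrin 15, leave C8' untouched and spare the acetonide, the benzyl ethers and the aryl methyl ethers.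

13 to 12. The two C–O bonds to the isopropylidene carbon are cut. The acetonide ties the C7 and C9 hydroxyls into a 1,3-dioxane, so the coupling meets no free hydroxyl next to the aryl ether. For the erythro diol the aryl and aryloxy groups are both equatorial (trans), so the ring forms without strain. The precursor 12 is the bare erythro diol.

12 to 11 to 10. The C7–O bond is the one re-made: 12 comes from reductive cleavage of the erythro ester-imide 11, and 11 from the threo aldol adduct 10 by SN2 inversion at C7. A directly anti-selective glycolate aldol would save a step, but its extension to an aryloxyacetyl donor with two ortho methoxy groups is untested. Reductions of a C7 ketone are biased toward threo. A dependable syn aldol followed by one clean inversion is therefore preferred. The forward steps must invert a benzylic carbinol without dehydration and then remove the auxiliary without β-elimination.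

10 to 5 plus 7. The C7–C8 bond is cut as an auxiliary-controlled boron aldol. This one step sets C8 in its final configuration and C7 in a defined (epimeric) one, from two achiral-chain partners of roughly half the size each. The (S)-4-benzyl auxiliary is chosen because its syn adduct has the C8 geometry of the target. The reaction passes through boron enolate 8 and boron aldolate 9.

5 to 2 plus 3, 2 to 1, and 7 to 6. The imide N–C bond is cut to acid 2 and auxiliary 3 (joined through mixed anhydride 4). The O–CH2 bond of 2 is a Williamson disconnection to phenol 1. The benzyl ether of 7 is cut to syringaldehyde 6. These are routine reactions on commercial materials.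

## Roads not taken

Alternative 1: The C1–C7 bond is cut. Aryllithium A1 would add at low temperature to the α-aryloxy aldehyde A2, which already carries the complete ring B with its protected chain, to give the carbinol A3. Its merit is economy of control: one pool-derived centre (C8) sets C7 by Felkin–Anh addition, which for a carbon nucleophile on an α-oxygenated aldehyde points to the erythro isomer, and no auxiliary or inversion is needed. Its weak points are the aldehyde and the selectivity. A2 is an α-aryloxy aldehyde with an acidic C8–H and would face a basic aryllithium. Lithium chelation by the aryloxy oxygen and its ortho methoxy groups favours the opposite (threo) face, so the Felkin–Anh preference is likely to be eroded. In step count for the C7/C8 core this road is probably shorter than the chosen one. The chosen plan sets against it a syn aldol whose outcome does not depend on a chelation balance, intermediates without an epimerisable aldehyde, and the fact that the C8' chain need not be built onto ring B beforehand.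

Alternative 2: The C7–H bond is made last on the keto ester A4, whose C8 epimerises rapidly. Hydrogenation with H2 and [RuCl(p-cymene)(BINAP)]Cl, a divalent ruthenium diphosphine catalyst, would funnel both C8 epimers into the hydroxy ester A5. Its merits are real: two stereocentres from one catalytic step, no auxiliary, no inversion. If it delivered A5 it would be the shortest entry to the erythro core and better than the chosen plan in atom and step economy. The weak point is the sense of diastereoselection. In the ruthenium-bound β-keto ester chelate, and equally in an outer-sphere Felkin-type transfer, acyclic α-oxygenated substrates are expected to give the syn (threo) isomer, whereas A5 is the anti (erythro) one. The step would have to run against the intrinsic bias. The acid-labile dioxolane of A4 would also have to survive a halide-containing ruthenium catalyst in hot alcohol. The chosen plan pays with a stoichiometric auxiliary and an extra inversion, but each stereochemical event follows its normal course.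

Alternative 3: The C8–H and C9–O bonds are made by hydroboration of the allylic alcohol A6 with 9-borabicyclo[3.3.1]nonane and oxidation with NaOH/H2O2, giving the diol A7. C7 can be set beforehand by catalytic asymmetric carbonyl reduction and would then direct C8 by minimising allylic strain. By analogy with 2-alkyl allylic alcohols this points to the anti (erythro) product, again without auxiliary or inversion, which is an advantage over the chosen plan. The weak point is mechanistic. Boron ends up on C9, β to the aryloxy group on C8, and β-aryloxy alkylboranes are prone to eliminate the phenoxide, which would remove ring B. The facial model is also calibrated for an alkyl substituent on the alkene, not an electron-rich aryloxy group. The chosen plan never places a metal or metalloid β to the C8–O bond and fixes the erythro relation by an SN2 event.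

All three alternatives need ring B to arrive with its chain attached and protected, so a C1'–C7' construction would still be required earlier. The chosen plan does this once, late and convergently.

Key step: step 8

Remark: compounds 1, 3, 6 and 14 are taken as purchased, 3 and 14 as single enantiomers. Unprimed locants (C7–C9) refer to the chain on ring A, primed ones (C1'–C9') to ring B and its chain.

Step 1
Reactants: 1 4-bromo-2,6-dimethoxyphenol
Product: 2 (4-bromo-2,6-dimethoxyphenoxy)acetic acid
Conditions: ClCH2CO2H, NaOH, H2O, 100 °C; then aq. HCl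
Reagents that add atoms: chloroacetic acid, OC(=O)CCl
Why: Williamson ether synthesis; the phenoxide displaces chloride from chloroacetate, and the aryl bromide is inert to aqueous base.

Step 2
Reactants: 2 (4-bromo-2,6-dimethoxyphenoxy)acetic acid; 3 (S)-4-benzyl-1,3-oxazolidin-2-one
Product: 5 (4S)-4-benzyl-3-[2-(4-bromo-2,6-dimethoxyphenoxy)acetyl]-1,3-oxazolidin-2-one, via mixed pivalic anhydride 4 (not isolated)
Conditions: PivCl, Et3N, THF, −20 °C; then 3, LiCl, −20 → 25 °C
Reagents that add atoms: none
Why: N-acylation of the oxazolidinone through the mixed anhydride; the lithium-activated auxiliary attacks the unhindered aryloxyacetyl carbonyl rather than the pivaloyl one.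

Step 3
Reactants: 6 syringaldehyde (4-hydroxy-3,5-dimethoxybenzaldehyde)
Product: 7 4-(benzyloxy)-3,5-dimethoxybenzaldehyde
Conditions: BnBr, K2CO3, DMF, 60 °C
Reagents that add atoms: benzyl bromide, BrCc1ccccc1
Why: Williamson benzylation of the phenol; the aldehyde is untouched under carbonate.

Step 4
Reactants: 5 (4S)-4-benzyl-3-[2-(4-bromo-2,6-dimethoxyphenoxy)acetyl]-1,3-oxazolidin-2-one; 7 4-(benzyloxy)-3,5-dimethoxybenzaldehyde
Product: 10 (4S)-4-benzyl-3-[(2S,3R)-3-[4-(benzyloxy)-3,5-dimethoxyphenyl]-2-(4-bromo-2,6-dimethoxyphenoxy)-3-hydroxypropanoyl]-1,3-oxazolidin-2-one (threo), via boron enolate 8 (not isolated), via boron aldolate 9 (not isolated)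
Conditions: Bu2BOTf, iPr2NEt, CH2Cl2, −78 → 0 °C; 7, −78 → 0 °C; then pH 7 buffer, MeOH, 30% H2O2, 0 °C
Reagents that add atoms: none
Why: Evans syn aldol. The (Z)-boron enolate 8 adds to 7 through a Zimmerman–Traxler chair on the enolate face away from the 4-benzyl group, which sets C8 in its final configuration (2S in the imide, 8R in the target). C7 is formed as the syn, threo epimer (3R) and is corrected in step 5.

Step 5
Reactants: 10 threo aldol adduct
Product: 11 (4S)-4-benzyl-3-[(2S,3S)-3-[4-(benzyloxy)-3,5-dimethoxyphenyl]-2-(4-bromo-2,6-dimethoxyphenoxy)-3-(4-nitrobenzoyloxy)propanoyl]-1,3-oxazolidin-2-one (erythro)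
Conditions: 4-O2NC6H4CO2H, PPh3, DIAD, toluene–THF, −20 → 0 °C
Reagents that add atoms: 4-nitrobenzoic acid, OC(=O)c1ccc(cc1)[N+](=O)[O-]
Why: Mitsunobu esterification; the carboxylate displaces the activated benzylic oxygen by SN2 with inversion, turning C7 from R to S and threo into erythro. The acidic nucleophile and low temperature are chosen to outrun dehydration.

Step 6
Reactants: 11 erythro 4-nitrobenzoate imide
Product: 12 (1S,2R)-1-[4-(benzyloxy)-3,5-dimethoxyphenyl]-2-(4-bromo-2,6-dimethoxyphenoxy)propane-1,3-diol
Conditions: LiBH4, THF–MeOH, 0 → 25 °C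
Reagents that add atoms: none
Why: Reductive removal of the acyloxazolidinone gives the C9 alcohol and hydride cleavage of the aryl ester frees the C7 hydroxyl. No stereocentre is a reacting carbon and the aryl bromide is inert to borohydride.

Step 7
Reactants: 12 erythro 1,3-diol
Product: 13 (4S,5R)-4-[4-(benzyloxy)-3,5-dimethoxyphenyl]-5-(4-bromo-2,6-dimethoxyphenoxy)-2,2-dimethyl-1,3-dioxane (trans)
Conditions: Me2C(OMe)2, PPTS (cat.), acetone, 25 °C
Reagents that add atoms: 2,2-dimethoxypropane, COC(C)(C)OC
Why: Acid-catalysed transacetalisation of the 1,3-diol; the erythro isomer gives the dioxane with aryl and aryloxy groups both equatorial, so closure is easy and no C–O bond at a stereocentre is broken.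

Step 8
Reactants: 13 bromoaryl erythro acetonide; 14 (S)-benzyl glycidyl ether [(2S)-2-(benzyloxymethyl)oxirane]
Product: 16 (2S)-1-(benzyloxy)-3-[4-{[(4S,5R)-4-[4-(benzyloxy)-3,5-dimethoxyphenyl]-2,2-dimethyl-1,3-dioxan-5-yl]oxy}-3,5-dimethoxyphenyl]propan-2-ol, via iodohydrin 15 (not isolated)
Conditions: NiCl2(dme) (10 mol %), 2,2'-bipyridine (10 mol %), NaI (25 mol %), Et3N·HCl (1 equiv), Zn powder (2 equiv), DMPU, 25 °C
Reagents that add atoms: none
Why: Iodide and the ammonium proton open 14 at its unsubstituted carbon to iodohydrin 15, while zinc reduces divalent nickel to the zerovalent bipyridine complex, which inserts into the C–Br bond of 13. The arylnickel bromide captures the primary C7' radical that nickel generates from 15 by iodine abstraction, and reductive elimination from the resulting trivalent aryl(alkyl)nickel forms the C1'–C7' bond; zinc returns nickel to the cycle. The closest known reaction type is the nickel-catalysed reductive cross-electrophile coupling of aryl halides with epoxides under iodide co-catalysis. No ring is closed and no stereocentre is created: the radical sits on C7', no bond to C8' is broken, and its S configuration is that of 14. The step needs terminal rather than internal opening, which SN2 attack of iodide secures (a titanocene co-catalyst would give the branched isomer). It also needs cross- rather than homo-coupling, which rests on the two electrophiles being activated differently (oxidative addition for the sp2 bromide, radical formation for the sp3 iodide). The bromide of 13 is para to the ether oxygen with both ortho positions free, so insertion is unhindered despite the electron-rich ring. The acetonide, benzyl ethers and methyl ethers are inert to zinc and to the weakly acidic ammonium salt.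

Step 9
Reactants: 16 coupled acetonide
Product: 17 (1S,2R)-1-[4-(benzyloxy)-3,5-dimethoxyphenyl]-2-{4-[(2S)-3-(benzyloxy)-2-hydroxypropyl]-2,6-dimethoxyphenoxy}propane-1,3-diol
Conditions: AcOH–THF–H2O (3:1:1), 40 °C
Reagents that add atoms: none
Why: Mild acetal hydrolysis; a 2,2-dimethyl-1,3-dioxane cleaves readily in weak acid. It is done while the ring A oxygen is still benzylated, so the C7 carbinol is not activated toward ionisation.

Step 10
Reactants: 17 bis-benzyl ether triol
Product: 18 (1S,2R)-2-{4-[(2S)-2,3-dihydroxypropyl]-2,6-dimethoxyphenoxy}-1-(4-hydroxy-3,5-dimethoxyphenyl)propane-1,3-diol (target)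
Conditions: H2 (1 atm), Pd/C (10 wt %), EtOAc–EtOH, 25 °C
Reagents that add atoms: none
Why: Catalytic hydrogenolysis of the aryl benzyl ether and the primary alkyl benzyl ether under neutral conditions; the secondary benzylic alcohol of arylglycerol aryl ethers is normally retained in such debenzylations.

## Compound list

1 | 4-bromo-2,6-dimethoxyphenol | COc1cc(Br)cc(OC)c1O | starting material
2 | (4-bromo-2,6-dimethoxyphenoxy)acetic acid | COc1cc(Br)cc(OC)c1OCC(=O)O | intermediate
3 | (S)-4-benzyl-1,3-oxazolidin-2-one | O=C1N[C@@H](Cc2ccccc2)CO1 | starting material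
4 | (4-bromo-2,6-dimethoxyphenoxy)acetic pivalic anhydride (formed in the flask) | CC(C)(C)C(=O)OC(=O)COc1c(OC)cc(Br)cc1OC | intermediate
5 | (4S)-4-benzyl-3-[2-(4-bromo-2,6-dimethoxyphenoxy)acetyl]-1,3-oxazolidin-2-one | O=C(COc1c(OC)cc(Br)cc1OC)N1[C@@H](Cc2ccccc2)COC1=O | intermediate
6 | syringaldehyde | COc1cc(C=O)cc(OC)c1O | starting material
7 | 4-(benzyloxy)-3,5-dimethoxybenzaldehyde | COc1cc(C=O)cc(OC)c1OCc1ccccc1 | intermediate
8 | (Z)-dibutylboron enolate of 5 (formed in the flask) | CCCCB(CCCC)O/C(=C\Oc1c(OC)cc(Br)cc1OC)N1[C@@H](Cc2ccccc2)COC1=O | intermediate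
9 | dibutylboron aldolate of 10 (formed in the flask) | COc1cc([C@@H](OB(CCCC)CCCC)[C@@H](C(=O)N2[C@@H](Cc3ccccc3)COC2=O)Oc4c(OC)cc(Br)cc4OC)cc(OC)c1OCc5ccccc5 | intermediate
10 | (4S)-4-benzyl-3-[(2S,3R)-3-[4-(benzyloxy)-3,5-dimethoxyphenyl]-2-(4-bromo-2,6-dimethoxyphenoxy)-3-hydroxypropanoyl]-1,3-oxazolidin-2-one | COc1cc([C@@H](O)[C@@H](C(=O)N2[C@@H](Cc3ccccc3)COC2=O)Oc4c(OC)cc(Br)cc4OC)cc(OC)c1OCc5ccccc5 | intermediate
11 | (4S)-4-benzyl-3-[(2S,3S)-3-[4-(benzyloxy)-3,5-dimethoxyphenyl]-2-(4-bromo-2,6-dimethoxyphenoxy)-3-(4-nitrobenzoyloxy)propanoyl]-1,3-oxazolidin-2-one | COc1cc([C@H](OC(=O)c6ccc(cc6)[N+](=O)[O-])[C@@H](C(=O)N2[C@@H](Cc3ccccc3)COC2=O)Oc4c(OC)cc(Br)cc4OC)cc(OC)c1OCc5ccccc5 | intermediate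
12 | (1S,2R)-1-[4-(benzyloxy)-3,5-dimethoxyphenyl]-2-(4-bromo-2,6-dimethoxyphenoxy)propane-1,3-diol | COc1cc([C@H](O)[C@@H](CO)Oc2c(OC)cc(Br)cc2OC)cc(OC)c1OCc3ccccc3 | intermediate
13 | (4S,5R)-4-[4-(benzyloxy)-3,5-dimethoxyphenyl]-5-(4-bromo-2,6-dimethoxyphenoxy)-2,2-dimethyl-1,3-dioxane | COc1cc([C@@H]2OC(C)(C)OC[C@H]2Oc3c(OC)cc(Br)cc3OC)cc(OC)c1OCc4ccccc4 | intermediate
14 | (S)-benzyl glycidyl ether | C1[C@H](O1)COCc2ccccc2 | starting material
15 | (2R)-1-(benzyloxy)-3-iodopropan-2-ol (formed in the flask) | IC[C@H](O)COCc1ccccc1 | intermediate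
16 | (2S)-1-(benzyloxy)-3-[4-{[(4S,5R)-4-[4-(benzyloxy)-3,5-dimethoxyphenyl]-2,2-dimethyl-1,3-dioxan-5-yl]oxy}-3,5-dimethoxyphenyl]propan-2-ol | COc1cc([C@@H]2OC(C)(C)OC[C@H]2Oc3c(OC)cc(C[C@H](O)COCc4ccccc4)cc3OC)cc(OC)c1OCc5ccccc5 | intermediate
17 | (1S,2R)-1-[4-(benzyloxy)-3,5-dimethoxyphenyl]-2-{4-[(2S)-3-(benzyloxy)-2-hydroxypropyl]-2,6-dimethoxyphenoxy}propane-1,3-diol | COc1cc([C@H](O)[C@@H](CO)Oc2c(OC)cc(C[C@H](O)COCc3ccccc3)cc2OC)cc(OC)c1OCc4ccccc4 | intermediate
18 | (1S,2R)-2-{4-[(2S)-2,3-dihydroxypropyl]-2,6-dimethoxyphenoxy}-1-(4-hydroxy-3,5-dimethoxyphenyl)propane-1,3-diol | COc1cc([C@H](O)[C@@H](CO)Oc2c(OC)cc(C[C@H](O)CO)cc2OC)cc(OC)c1O | target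

## Step count and least certain steps

Total: 10 steps. Longest linear sequence: 9 steps (steps 1, 2, 4, 5, 6, 7, 8, 9, 10, from 1); step 3 is a one-step branch.

Step 8 (key step). The most likely failures are reductive homocoupling or hydrodebromination of the aryl bromide, if radical generation from the iodohydrin lags behind oxidative addition, and slow insertion of nickel into the electron-rich arene. Erosion of terminal regioselectivity or partial acetonide loss to the ammonium salt are lesser concerns. The fallback reverses the polarity of the same bond formation. It sets out from 13: bromine–lithium exchange with t-BuLi (2 equiv) in THF at −78 °C gives the aryllithium F1, which is treated with 14 and BF3·OEt2 at −78 °C. Lewis acid-assisted attack at the terminal epoxide carbon returns to the route at 16, with C8' untouched.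

Step 5. The most likely failure is dehydration of the activated β-hydroxy imide (E1cB loss across C7–C8, favoured by the acidic C8–H). Partial ionisation at the electron-rich benzylic carbon, giving incomplete inversion, is the second risk. The fallback is a redox inversion that sets out from 10 and returns at 12. LiBH4 gives the threo diol F2. TBSCl/imidazole gives the primary silyl ether F3. Dess–Martin periodinane with NaHCO3 gives the ketone F4. Zn(BH4)2 in Et2O at low temperature, with zinc chelated between the carbonyl and aryloxy oxygens so that hydride enters from the hydrogen side of C8, gives the erythro alcohol F5. Bu4NF then gives 12.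

Step 6. The most likely failure is β-elimination of 4-nitrobenzoate from the β-acyloxy imide under the basic hydride before the imide carbonyl is reduced. The fallback moves the inversion behind auxiliary removal; it sets out from 10 and returns at 12. It goes through the threo diol F2 and the silyl ether F3 (as above). Mitsunobu reaction of F3 with 4-nitrobenzoic acid, now without an acidifying carbonyl next to C8, gives the inverted ester F6. K2CO3 in MeOH gives the erythro alcohol F5, and Bu4NF gives 12.

Step 9. The most likely failure is acid-promoted ionisation at benzylic C7, leading to epimerisation or solvolysis before the acetal is fully cleaved. The fallback replaces the acid-labile tether by a fluoride-labile one; it sets out from 12 and returns at 17. tBu2Si(OTf)2 with 2,6-lutidine gives the cyclic silylene F7. Coupling with 14 under the conditions of step 8 gives the carbinol F8. HF·pyridine in THF–pyridine at 0 °C then frees 17.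

## Further compounds

F1 | step 8 | {4-[(4S,5R)-4-[4-(benzyloxy)-3,5-dimethoxyphenyl]-2,2-dimethyl-1,3-dioxan-5-yl]oxy-3,5-dimethoxyphenyl}lithium | COc1cc([C@@H]2OC(C)(C)OC[C@H]2Oc3c(OC)cc([Li])cc3OC)cc(OC)c1OCc4ccccc4
F2 | step 5 | (1R,2R)-1-[4-(benzyloxy)-3,5-dimethoxyphenyl]-2-(4-bromo-2,6-dimethoxyphenoxy)propane-1,3-diol | COc1cc([C@@H](O)[C@@H](CO)Oc2c(OC)cc(Br)cc2OC)cc(OC)c1OCc3ccccc3
F3 | step 5 | (1R,2R)-1-[4-(benzyloxy)-3,5-dimethoxyphenyl]-2-(4-bromo-2,6-dimethoxyphenoxy)-3-[(tert-butyldimethylsilyl)oxy]propan-1-ol | COc1cc([C@@H](O)[C@@H](CO[Si](C)(C)C(C)(C)C)Oc2c(OC)cc(Br)cc2OC)cc(OC)c1OCc3ccccc3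
F4 | step 5 | (2R)-1-[4-(benzyloxy)-3,5-dimethoxyphenyl]-2-(4-bromo-2,6-dimethoxyphenoxy)-3-[(tert-butyldimethylsilyl)oxy]propan-1-one | COc1cc(C(=O)[C@@H](CO[Si](C)(C)C(C)(C)C)Oc2c(OC)cc(Br)cc2OC)cc(OC)c1OCc3ccccc3
F5 | step 5 | (1S,2R)-1-[4-(benzyloxy)-3,5-dimethoxyphenyl]-2-(4-bromo-2,6-dimethoxyphenoxy)-3-[(tert-butyldimethylsilyl)oxy]propan-1-ol | COc1cc([C@H](O)[C@@H](CO[Si](C)(C)C(C)(C)C)Oc2c(OC)cc(Br)cc2OC)cc(OC)c1OCc3ccccc3
F6 | step 6 | (1S,2R)-1-[4-(benzyloxy)-3,5-dimethoxyphenyl]-2-(4-bromo-2,6-dimethoxyphenoxy)-3-[(tert-butyldimethylsilyl)oxy]propyl 4-nitrobenzoate | COc1cc([C@H](OC(=O)c2ccc(cc2)[N+](=O)[O-])[C@@H](CO[Si](C)(C)C(C)(C)C)Oc3c(OC)cc(Br)cc3OC)cc(OC)c1OCc4ccccc4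
F7 | step 9 | (4S,5R)-4-[4-(benzyloxy)-3,5-dimethoxyphenyl]-5-(4-bromo-2,6-dimethoxyphenoxy)-2,2-di-tert-butyl-1,3,2-dioxasilinane | COc1cc([C@@H]2O[Si](C(C)(C)C)(C(C)(C)C)OC[C@H]2Oc3c(OC)cc(Br)cc3OC)cc(OC)c1OCc4ccccc4
F8 | step 9 | (2S)-1-(benzyloxy)-3-[4-{[(4S,5R)-4-[4-(benzyloxy)-3,5-dimethoxyphenyl]-2,2-di-tert-butyl-1,3,2-dioxasilinan-5-yl]oxy}-3,5-dimethoxyphenyl]propan-2-ol | COc1cc([C@@H]2O[Si](C(C)(C)C)(C(C)(C)C)OC[C@H]2Oc3c(OC)cc(C[C@H](O)COCc4ccccc4)cc3OC)cc(OC)c1OCc5ccccc5
A1 | alternative 1 | [4-(benzyloxy)-3,5-dimethoxyphenyl]lithium | [Li]c1cc(OC)c(OCc2ccccc2)c(OC)c1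
A2 | alternative 1 | (2R)-2-{4-[(4S)-2,2-dimethyl-1,3-dioxolan-4-yl]methyl-2,6-dimethoxyphenoxy}-3-[(triisopropylsilyl)oxy]propanal | O=C[C@@H](CO[Si](C(C)C)(C(C)C)C(C)C)Oc1c(OC)cc(C[C@H]2COC(C)(C)O2)cc1OC
A3 | alternative 1 | (1S,2R)-1-[4-(benzyloxy)-3,5-dimethoxyphenyl]-2-{4-[(4S)-2,2-dimethyl-1,3-dioxolan-4-yl]methyl-2,6-dimethoxyphenoxy}-3-[(triisopropylsilyl)oxy]propan-1-ol | COc1cc([C@H](O)[C@@H](CO[Si](C(C)C)(C(C)C)C(C)C)Oc2c(OC)cc(C[C@H]3COC(C)(C)O3)cc2OC)cc(OC)c1OCc1ccccc1
A4 | alternative 2 | ethyl 3-[4-(benzyloxy)-3,5-dimethoxyphenyl]-2-{4-[(4S)-2,2-dimethyl-1,3-dioxolan-4-yl]methyl-2,6-dimethoxyphenoxy}-3-oxopropanoate (both C2 epimers) | COc1cc(C(=O)C(C(=O)OCC)Oc2c(OC)cc(C[C@H]3COC(C)(C)O3)cc2OC)cc(OC)c1OCc1ccccc1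
A5 | alternative 2 | ethyl (2S,3S)-3-[4-(benzyloxy)-3,5-dimethoxyphenyl]-2-{4-[(4S)-2,2-dimethyl-1,3-dioxolan-4-yl]methyl-2,6-dimethoxyphenoxy}-3-hydroxypropanoate | COc1cc([C@H](O)[C@@H](C(=O)OCC)Oc2c(OC)cc(C[C@H]3COC(C)(C)O3)cc2OC)cc(OC)c1OCc1ccccc1
A6 | alternative 3 | (1S)-1-[4-(benzyloxy)-3,5-dimethoxyphenyl]-2-{4-[(4S)-2,2-dimethyl-1,3-dioxolan-4-yl]methyl-2,6-dimethoxyphenoxy}prop-2-en-1-ol | COc1cc([C@H](O)C(=C)Oc2c(OC)cc(C[C@H]3COC(C)(C)O3)cc2OC)cc(OC)c1OCc1ccccc1
A7 | alternative 3 | (1S,2R)-1-[4-(benzyloxy)-3,5-dimethoxyphenyl]-2-{4-[(4S)-2,2-dimethyl-1,3-dioxolan-4-yl]methyl-2,6-dimethoxyphenoxy}propane-1,3-diol | COc1cc([C@H](O)[C@@H](CO)Oc2c(OC)cc(C[C@H]3COC(C)(C)O3)cc2OC)cc(OC)c1OCc1ccccc1
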